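**Retrosynthetic overview**
1. Numbering follows 1H-isochromen-8-one: C1H2, O2, C3, C4, C4a, C5H2, C6, C7, C8=O, C8a. The carbocycle is ring A and the pyran is ring B. The plan rests on one feature: C4a is the β-carbon of the C8=O/C8a=C4a enone. C3 carries both O2 and the propenol chain. Once C3–C4 is written as an alkyne, C3 becomes the δ-carbon of that enone and closes a six-membered ring with the oxygen on C1.
2. Key disconnection (ring B, made last), both bonds in one flask. C4–C4a comes from Sonogashira coupling of a ring A vinylogous acid chloride bearing the C8a–CH2OH group with the O-silylated (E)-pentenyne. O2–C3 comes from 6-endo oxa-1,6-addition of the C1 hydroxyl to the resulting ynenone.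
3. Ring A (made first) closes at C8a–C4a by a Dieckmann-type Claisen condensation of a keto ester. The keto ester is built from 2-C-methyl-D-erythrono-1,4-lactone, which supplies C5–C8 and both stereocentres. C4a comes from a Wittig homologation, C8a from MeMgBr, and C1 with O2 from a Stille hydroxymethylation.
4. Order of events: the C4a leaving group is set before C1, because a 2-hydroxymethyl-1,3-dione would dehydrate. It is chloride so that the C8a iodide can be coupled first. The acetonide is removed before ring B exists, because the dienol ether and the allylic silyl ether would not survive aqueous acid.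
5. Endgame: C6-selective acylation by bis-silylated orsellinoyl chloride, then one global desilylation.

Key step: step 13

Remark: (E)-pent-2-en-4-yn-1-ol is taken as the geometrically pure E isomer, and atom labels in all steps are those of the target skeleton given above.

Step 1
Reactants: 1 2-C-methyl-D-erythrono-1,4-lactone [(3R,4R)-3,4-dihydroxy-3-methyloxolan-2-one]
Product: 2 2,3-O-isopropylidene-2-C-methyl-D-erythrono-1,4-lactone (cis-fused acetonide of 1)
Conditions: Me2C(OMe)2, TsOH·H2O (cat.), acetone, rt
Reagents that add atoms: 2,2-dimethoxypropane, COC(C)(C)OC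
Why: Acid-catalysed transketalisation (acetonide formation) is favoured for the cis diol on the five-membered lactone and touches neither stereocentre.

Step 2
Reactants: 2 2,3-O-isopropylidene-2-C-methyl-D-erythrono-1,4-lactone
Product: 3 (4R,5R)-5-(hydroxymethyl)-N-methoxy-N,2,2,4-tetramethyl-1,3-dioxolane-4-carboxamide
Conditions: MeNH(OMe)·HCl, AlMe3, CH2Cl2, 0 °C → rt; aq. potassium sodium tartrate
Reagents that add atoms: N,O-dimethylhydroxylamine hydrochloride, CNOC.Cl
Why: Aluminium amide aminolysis of a lactone opens the ring at C8 without epimerisation, and the N-methoxy-N-methyl amide is chosen because a cis 4-hydroxy ester would relactonise at once.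

Step 3
Reactants: 3 (4R,5R)-5-(hydroxymethyl)-N-methoxy-N,2,2,4-tetramethyl-1,3-dioxolane-4-carboxamide
Product: 4 (4R,5S)-5-formyl-N-methoxy-N,2,2,4-tetramethyl-1,3-dioxolane-4-carboxamide (same spatial arrangement as 3; the descriptor changes by priority only)
Conditions: Dess–Martin periodinane, pyridine, CH2Cl2, 0 °C → rt
Reagents that add atoms: none
Why: Dess–Martin oxidation stops at the aldehyde under almost neutral conditions and so keeps the C6 stereocentre next to the new formyl group, and going through an aldehyde means that no leaving group is ever placed on C5, where the cis C8 carbonyl oxygen would displace it.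

Step 4
Reactants: 4 (4R,5S)-5-formyl-N-methoxy-N,2,2,4-tetramethyl-1,3-dioxolane-4-carboxamide
Product: 5 (4R,5R)-N-methoxy-5-(2-methoxyethenyl)-N,2,2,4-tetramethyl-1,3-dioxolane-4-carboxamide (E/Z mixture expected, both isomers converge in step 6)
Conditions: MeOCH2PPh3Cl, KN(SiMe3)2, THF, −78 → 0 °C
Reagents that add atoms: (methoxymethyl)triphenylphosphonium chloride, COC[P+](c1ccccc1)(c1ccccc1)c1ccccc1.[Cl-]
Why: Wittig methoxymethylenation adds C4a as a masked carboxyl carbon, since the non-stabilised ylide takes the aldehyde at low temperature much faster than the aldehyde enolises or the hindered amide is attacked.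

Step 5
Reactants: 5 (4R,5R)-N-methoxy-5-(2-methoxyethenyl)-N,2,2,4-tetramethyl-1,3-dioxolane-4-carboxamide
Product: 6 1-[(4R,5R)-5-(2-methoxyethenyl)-2,2,4-trimethyl-1,3-dioxolan-4-yl]ethanone (E/Z mixture)
Conditions: MeMgBr, THF, −20 → 0 °C; aq. NH4Cl
Reagents that add atoms: methylmagnesium bromide, C[Mg]Br
Why: Grignard addition to the N-methoxy-N-methyl amide gives a chelated tetrahedral adduct that collapses to the methyl ketone only on work-up, which brings in C8a without over-addition while the enol ether is inert.

Step 6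
Reactants: 6 1-[(4R,5R)-5-(2-methoxyethenyl)-2,2,4-trimethyl-1,3-dioxolan-4-yl]ethanone
Product: 7 methyl 2-[(4R,5R)-5-acetyl-2,2,5-trimethyl-1,3-dioxolan-4-yl]acetate
Conditions: pyridinium chlorochromate, 4 Å MS, CH2Cl2, rt
Reagents that add atoms: pyridinium chlorochromate, [O-][Cr](=O)(=O)Cl.c1cc[nH+]cc1
Why: Chlorochromate oxidation of an enol ether to the ester (attack on the electron-rich alkene, then 1,2-hydride shift) turns C4a into the acyl acceptor in one operation and leaves ketone and acetonide alone.

Step 7
Reactants: 7 methyl 2-[(4R,5R)-5-acetyl-2,2,5-trimethyl-1,3-dioxolan-4-yl]acetate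
Product: 8 (3aR,7aR)-2,2,3a-trimethyl-7,7a-dihydro-3aH-1,3-benzodioxole-4,6(5H)-dione (ring A dione: C8 and C4a carbonyls, C8a methylene, 6,7-acetonide)
Conditions: LiN(SiMe3)2 (2.2 equiv), THF, −78 → 0 °C; cold 1 M HCl to pH 4
Reagents that add atoms: none
Why: In this intramolecular Claisen (Dieckmann-type) condensation C7 is quaternary, so the ketone can enolise only at C8a, the two arms are cis on the dioxolane, and the six-membered dione is drained as its stabilised enolate, which also protects the C6–O bond from β-elimination.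

Step 8
Reactants: 8 (3aR,7aR)-2,2,3a-trimethyl-7,7a-dihydro-3aH-1,3-benzodioxole-4,6(5H)-dione
Product: 9 (3aR,7aR)-6-hydroxy-5-iodo-2,2,3a-trimethyl-7,7a-dihydro-1,3-benzodioxol-4(3aH)-one (C8a-iodo dione, drawn as the C4a enol)
Conditions: N-iodosuccinimide, MeCN, 0 °C, dark
Reagents that add atoms: N-iodosuccinimide, O=C1CCC(=O)N1I
Why: Electrophilic iodination of the enolised 1,3-dione takes place at its only nucleophilic carbon, C8a.

Step 9
Reactants: 9 (3aR,7aR)-6-hydroxy-5-iodo-2,2,3a-trimethyl-7,7a-dihydro-1,3-benzodioxol-4(3aH)-one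
Product: 10 (3aR,7aR)-6-chloro-5-iodo-2,2,3a-trimethyl-7,7a-dihydro-1,3-benzodioxol-4(3aH)-one
Conditions: (COCl)2, DMF (cat.), CH2Cl2, 0 °C → rt
Reagents that add atoms: oxalyl chloride, O=C(Cl)C(=O)Cl
Why: Oxalyl chloride with catalytic DMF turns a cyclic 1,3-dione into its vinylogous acid chloride, here by activation of the less hindered enol oxygen on C4a (the C8 oxygen is shielded by quaternary C7) and ipso attack of chloride, and it is done before C1 is added because a 2-(hydroxymethyl)-1,3-dione would lose water.

Step 10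
Reactants: 10 (3aR,7aR)-6-chloro-5-iodo-2,2,3a-trimethyl-7,7a-dihydro-1,3-benzodioxol-4(3aH)-one
Product: 11 (3aR,7aR)-6-chloro-5-(hydroxymethyl)-2,2,3a-trimethyl-7,7a-dihydro-1,3-benzodioxol-4(3aH)-one
Conditions: Bu3SnCH2OH, Pd2(dba)3 (2.5 mol %), AsPh3 (20 mol %), CuI (10 mol %), NMP, rt → 45 °C
Reagents that add atoms: (tributylstannyl)methanol, CCCC[Sn](CCCC)(CCCC)CO
Why: This is a Stille hydroxymethylation of an α-iodoenone, in which zerovalent palladium carrying the weak donor AsPh3 inserts into the carbon–iodine bond at C8a far below the temperature at which the carbon–chlorine bond at C4a responds (a C4a sulfonate would compete), and copper-assisted transfer of CH2OH from tin then sets C8a–C1.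

Step 11
Reactants: 11 (3aR,7aR)-6-chloro-5-(hydroxymethyl)-2,2,3a-trimethyl-7,7a-dihydro-1,3-benzodioxol-4(3aH)-one
Product: 12 (5R,6R)-3-chloro-5,6-dihydroxy-2-(hydroxymethyl)-6-methylcyclohex-2-en-1-one (key-step precursor)
Conditions: TFA, H2O, CH2Cl2, 0 °C → rt
Reagents that add atoms: none
Why: Acid hydrolysis of the acetonide is placed here, where vinylogous chloride, enone and allylic alcohol tolerate it, because later the dienol ether and the allylic silyl ether would not.

Step 12
Reactants: 13 (E)-pent-2-en-4-yn-1-ol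
Product: 14 (E)-5-(tert-butyldimethylsilyloxy)pent-3-en-1-yne
Conditions: TBSCl, imidazole, CH2Cl2, 0 °C → rt
Reagents that add atoms: tert-butyldimethylsilyl chloride, CC(C)(C)[Si](C)(C)Cl
Why: Standard silylation of a primary allylic alcohol leaves the alkyne C–H and the E alkene untouched.

Step 13
Reactants: 12 (5R,6R)-3-chloro-5,6-dihydroxy-2-(hydroxymethyl)-6-methylcyclohex-2-en-1-one; 14 (E)-5-(tert-butyldimethylsilyloxy)pent-3-en-1-yne
Product: 16 (6R,7R)-3-[(E)-3-(tert-butyldimethylsilyloxy)prop-1-enyl]-6,7-dihydroxy-7-methyl-1,5,6,7-tetrahydro-8H-isochromen-8-one, via ynenone 15 (not isolated)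
Conditions: PdCl2(PPh3)2 (5 mol %), CuI (5 mol %), iPr2NEt, degassed DMF, rt → 50 °C; then DBU (0.2 equiv), rt
Reagents that add atoms: none
Why: Zerovalent palladium adds oxidatively to the carbon–chlorine bond at C4a of the vinylogous acid chloride (an insertion of addition–elimination character that the C8 carbonyl accelerates), the copper acetylide of 14 transmetalates, and reductive elimination forms C4–C4a to give ynenone 15. In 15 the alkyne is polarised through C4a=C8a by the C8 carbonyl, so C3 is the δ-acceptor carbon, the C1 hydroxyl adds to it under amine and DBU catalysis, and protonation at C4 gives the dienol ether conjugated with the ketone. The closest known chemistry is the tandem Sonogashira coupling and cycloisomerisation of ortho-halobenzyl alcohols and β-halo enones to isochromenes and pyrans. Ring B closes in the 6-endo-dig mode, no stereocentre is formed, and C6, C7 and the E alkene of 14 are spectators. The step needs 6-endo closure at C3 over 5-exo closure at C4, which would run on to a fused furan, and since attack at C4 is an anti-Michael addition opened only by strong base or carbophilic metals, mild base and a low copper load keep the reaction in the Michael-type channel. A tertiary amine is used because a secondary amine would displace the C4a chloride, and the C6 and C7 hydroxyls cannot reach the alkyne.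

Step 14
Reactants: 17 orsellinic acid (2,4-dihydroxy-6-methylbenzoic acid)
Product: 19 2,4-bis(tert-butyldimethylsilyloxy)-6-methylbenzoic acid, via silyl ester 18 (not isolated)
Conditions: TBSCl (3.5 equiv), imidazole, DMF, rt; then AcOH, THF, H2O, rt
Reagents that add atoms: tert-butyldimethylsilyl chloride, CC(C)(C)[Si](C)(C)Cl
Why: Exhaustive silylation followed by selective hydrolysis of the far more labile silyl ester is the usual way to O-silylated hydroxybenzoic acids, and room temperature avoids decarboxylation of orsellinic acid.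

Step 15
Reactants: 16 (6R,7R)-3-[(E)-3-(tert-butyldimethylsilyloxy)prop-1-enyl]-6,7-dihydroxy-7-methyl-1,5,6,7-tetrahydro-8H-isochromen-8-one; 19 2,4-bis(tert-butyldimethylsilyloxy)-6-methylbenzoic acid
Product: 21 tris-O-TBS entonaemin A (C6 ester of diol 16 and acid 19; C7 hydroxyl free), via acid chloride 20 (not isolated)
Conditions: 19, 1-chloro-N,N,2-trimethylprop-1-en-1-amine, CH2Cl2, 0 °C; then 16, pyridine, DMAP (cat.), 0 °C → rt
Reagents that add atoms: none
Why: Acylation by an acid chloride made under neutral conditions (α-chloroenamine) with DMAP catalysis takes the secondary C6 hydroxyl with retention while the tertiary C7 hydroxyl next to the ketone is too hindered, and the weak base avoids vinylogous β-elimination of the new ester.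

Step 16
Reactants: 21 tris-O-TBS entonaemin A
Product: 22 entonaemin A
Conditions: HF·pyridine, pyridine, THF, 0 °C → rt
Reagents that add atoms: none
Why: Buffered fluoride cleaves the two aryl silyl ethers and the primary allylic silyl ether in one operation near neutral pH, so that the dienol ether, the C6 ester and the allylic alcohol are not put at risk.

**Compound list**
1 | 2-C-methyl-D-erythrono-1,4-lactone | O[C@@H]1COC(=O)[C@]1(C)O | starting material
2 | 2,3-O-isopropylidene-2-C-methyl-D-erythrono-1,4-lactone | CC1(C)O[C@@H]2COC(=O)[C@]2(C)O1 | intermediate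
3 | (4R,5R)-5-(hydroxymethyl)-N-methoxy-N,2,2,4-tetramethyl-1,3-dioxolane-4-carboxamide | CC1(C)O[C@H](CO)[C@](C)(C(=O)N(C)OC)O1 | intermediate
4 | (4R,5S)-5-formyl-N-methoxy-N,2,2,4-tetramethyl-1,3-dioxolane-4-carboxamide | CC1(C)O[C@H](C=O)[C@](C)(C(=O)N(C)OC)O1 | intermediate
5 | (4R,5R)-N-methoxy-5-(2-methoxyethenyl)-N,2,2,4-tetramethyl-1,3-dioxolane-4-carboxamide (E/Z) | CC1(C)O[C@H](C=COC)[C@](C)(C(=O)N(C)OC)O1 | intermediate
6 | 1-[(4R,5R)-5-(2-methoxyethenyl)-2,2,4-trimethyl-1,3-dioxolan-4-yl]ethanone (E/Z) | CC1(C)O[C@H](C=COC)[C@](C)(C(C)=O)O1 | intermediate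
7 | methyl 2-[(4R,5R)-5-acetyl-2,2,5-trimethyl-1,3-dioxolan-4-yl]acetate | CC1(C)O[C@H](CC(=O)OC)[C@](C)(C(C)=O)O1 | intermediate
8 | (3aR,7aR)-2,2,3a-trimethyl-7,7a-dihydro-3aH-1,3-benzodioxole-4,6(5H)-dione | CC1(C)O[C@@H]2CC(=O)CC(=O)[C@]2(C)O1 | intermediate
9 | (3aR,7aR)-6-hydroxy-5-iodo-2,2,3a-trimethyl-7,7a-dihydro-1,3-benzodioxol-4(3aH)-one | CC1(C)O[C@@H]2CC(O)=C(I)C(=O)[C@]2(C)O1 | intermediate
10 | (3aR,7aR)-6-chloro-5-iodo-2,2,3a-trimethyl-7,7a-dihydro-1,3-benzodioxol-4(3aH)-one | CC1(C)O[C@@H]2CC(Cl)=C(I)C(=O)[C@]2(C)O1 | intermediate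
11 | (3aR,7aR)-6-chloro-5-(hydroxymethyl)-2,2,3a-trimethyl-7,7a-dihydro-1,3-benzodioxol-4(3aH)-one | CC1(C)O[C@@H]2CC(Cl)=C(CO)C(=O)[C@]2(C)O1 | intermediate
12 | (5R,6R)-3-chloro-5,6-dihydroxy-2-(hydroxymethyl)-6-methylcyclohex-2-en-1-one | O[C@@H]1CC(Cl)=C(CO)C(=O)[C@]1(C)O | intermediate
13 | (E)-pent-2-en-4-yn-1-ol | C#C/C=C/CO | starting material
14 | (E)-5-(tert-butyldimethylsilyloxy)pent-3-en-1-yne | C#C/C=C/CO[Si](C)(C)C(C)(C)C | intermediate
15 | (5R,6R)-3-[(E)-5-(tert-butyldimethylsilyloxy)pent-3-en-1-ynyl]-5,6-dihydroxy-2-(hydroxymethyl)-6-methylcyclohex-2-en-1-one | O[C@@H]1CC(C#C/C=C/CO[Si](C)(C)C(C)(C)C)=C(CO)C(=O)[C@]1(C)O | intermediate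
16 | (6R,7R)-3-[(E)-3-(tert-butyldimethylsilyloxy)prop-1-enyl]-6,7-dihydroxy-7-methyl-1,5,6,7-tetrahydro-8H-isochromen-8-one | O[C@@H]1CC2=C(COC(/C=C/CO[Si](C)(C)C(C)(C)C)=C2)C(=O)[C@]1(C)O | intermediate
17 | orsellinic acid | Cc1cc(O)cc(O)c1C(=O)O | starting material
18 | tert-butyldimethylsilyl 2,4-bis(tert-butyldimethylsilyloxy)-6-methylbenzoate | Cc1cc(O[Si](C)(C)C(C)(C)C)cc(O[Si](C)(C)C(C)(C)C)c1C(=O)O[Si](C)(C)C(C)(C)C | intermediate
19 | 2,4-bis(tert-butyldimethylsilyloxy)-6-methylbenzoic acid | Cc1cc(O[Si](C)(C)C(C)(C)C)cc(O[Si](C)(C)C(C)(C)C)c1C(=O)O | intermediate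
20 | 2,4-bis(tert-butyldimethylsilyloxy)-6-methylbenzoyl chloride | Cc1cc(O[Si](C)(C)C(C)(C)C)cc(O[Si](C)(C)C(C)(C)C)c1C(=O)Cl | intermediate
21 | tris-O-TBS entonaemin A | Cc1cc(O[Si](C)(C)C(C)(C)C)cc(O[Si](C)(C)C(C)(C)C)c1C(=O)O[C@@H]1CC2=C(COC(/C=C/CO[Si](C)(C)C(C)(C)C)=C2)C(=O)[C@]1(C)O | intermediate
22 | entonaemin A | Cc1cc(O)cc(O)c1C(=O)O[C@@H]1CC2=C(COC(/C=C/CO)=C2)C(=O)[C@]1(C)O | target

Total step count: 16. Longest linear sequence: 14 (steps 1–11, 13, 15, 16).

**Steps most likely to fail**

Step 13 (key step). Oxidative addition at the tetrasubstituted carbon–chlorine bond may be slow. The alkyne may homocouple while the chloride waits. Ring closure may drift into the 5-exo mode and then aromatise under the metals present. The fallback takes the cascade apart and changes the electrophile. Setting out from 12, halide exchange by addition–elimination (NaI, AcOH cat., acetone) should give (5R,6R)-5,6-dihydroxy-2-(hydroxymethyl)-3-iodo-6-methylcyclohex-2-en-1-one F1. F1 should couple with 14 at room temperature (same catalyst pair, iPr2NEt, THF), so that ynenone 15 can be isolated and freed from palladium and copper. Ynenone 15 is then closed in a separate, metal-free operation with catalytic DBU in MeCN, where only the Michael-type 6-endo channel is open. The route is rejoined at 16.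

Step 10. The iodide may be lost by protodeiodination, the sp3 group may transfer slowly from tin, and insertion into the carbon–chlorine bond may set in once the mixture is warmed. The fallback needs no cross-coupling and brings C1 in at the aldehyde level, bypassing steps 8–10. Setting out from dione 8, condensation with Me2NCH(OMe)2 in toluene should give the enaminodione (3aR,7aR)-5-(dimethylaminomethylidene)-2,2,3a-trimethyl-7,7a-dihydro-3aH-1,3-benzodioxole-4,6(5H)-dione F2. Oxalyl chloride in CH2Cl2 should replace the less hindered C4a oxygen and give the chloro iminium chloride F3. Aqueous NaHCO3 should hydrolyse F3 to (3aR,7aR)-6-chloro-2,2,3a-trimethyl-4-oxo-3a,4,7,7a-tetrahydro-1,3-benzodioxole-5-carbaldehyde F4. This is a haloformylation of the Vilsmeier–Haack–Arnold type run in two stages. NaBH(OAc)3 in CH2Cl2 reduces aldehydes but not hindered ketones. It should take F4 to the allylic alcohol, and the route is rejoined at 11.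

Step 15. Acylation by the doubly ortho-substituted aroyl chloride may be sluggish. Long exposure to base could then bring on vinylogous β-elimination of the new ester. The fallback activates the alcohol instead of the acid. Setting out from 16, Bu2SnO (MeOH, 60 °C, then evaporation) should give the 6,7-O-dibutylstannylene acetal of 16 F5. In CH2Cl2 without any amine, F5 should react with acid chloride 20 at the secondary oxygen and give the C7 chlorodibutylstannyl ether of 21 F6. Aqueous work-up frees the C7 hydroxyl, and the route is rejoined at 21.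

Further compounds
F1 | step 13 | (5R,6R)-5,6-dihydroxy-2-(hydroxymethyl)-3-iodo-6-methylcyclohex-2-en-1-one | O[C@@H]1CC(I)=C(CO)C(=O)[C@]1(C)O
F2 | step 10 | (3aR,7aR)-5-(dimethylaminomethylidene)-2,2,3a-trimethyl-7,7a-dihydro-3aH-1,3-benzodioxole-4,6(5H)-dione | CC1(C)O[C@@H]2CC(=O)C(=CN(C)C)C(=O)[C@]2(C)O1
F3 | step 10 | chloro iminium chloride (C4a chloride, C8a–CH=NMe2 cation) | CC1(C)O[C@@H]2CC(Cl)=C(C=[N+](C)C)C(=O)[C@]2(C)O1.[Cl-]
F4 | step 10 | (3aR,7aR)-6-chloro-2,2,3a-trimethyl-4-oxo-3a,4,7,7a-tetrahydro-1,3-benzodioxole-5-carbaldehyde | CC1(C)O[C@@H]2CC(Cl)=C(C=O)C(=O)[C@]2(C)O1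
F5 | step 15 | 6,7-O-dibutylstannylene acetal of 16 | CCCC[Sn]1(CCCC)O[C@@H]2CC3=C(COC(/C=C/CO[Si](C)(C)C(C)(C)C)=C3)C(=O)[C@]2(C)O1
F6 | step 15 | C7 chlorodibutylstannyl ether of 21 | Cc1cc(O[Si](C)(C)C(C)(C)C)cc(O[Si](C)(C)C(C)(C)C)c1C(=O)O[C@@H]1CC2=C(COC(/C=C/CO[Si](C)(C)C(C)(C)C)=C2)C(=O)[C@]1(C)O[Sn](Cl)(CCCC)CCCC
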